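**Plan** (labdane numbering; α = face of H-5, β = face of CH3-20; the target is 18-acetoxylabda-8(17),13E-dien-15-oic acid)
- Retrosynthesis: cut the allyl ester, the C8=C17/H-7 allylic transposition, C13=C14 (olefination), C11–C12 (borane alkylation) and C9=C11 (methylenation). Then reverse a 1,2-shift of C3 from C4 back to C18, which opens ring A to a seven-membered ring C10–C1–C2–C3–C18–C4–C5. Cut its C4=C18 alkene by metathesis and the two C10–C bonds as enolate alkylations of carvone.
- Forward: ring B is (R)-carvone. C20 and a pentenyl arm go onto C10, and ring-closing metathesis of the pentenyl and isopropenyl arms closes the seven-membered ring. Epoxidation and a Lewis-acid 1,2-shift contract it to ring A, then the side chain is built on the C9 ketone and C7=C8 is moved to C8=C17.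
- Enabling feature: the trisubstituted alkene C4(CH3)=C18H inside the seven-membered ring, with C4 bonded to ring-fusion carbon C5. Its epoxide ionises at tertiary C4 and ring carbon C3 shifts from C18 to C4, so C18 leaves the ring as the formyl group on the new quaternary C4 and ring A (C1–C5, C10) appears in its final size.
- Stereochemistry: C5 from (R)-carvone; C10 by alkylation anti to the isopropenyl group; C4 by α-epoxidation (anti to C20) and the stereospecific anti 1,2-shift; C9 by hydroboration from the α face; 13E by Horner–Wadsworth–Emmons olefination.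
- The carvone enone keeps the ring B alkene inert during the ring A chemistry, and its methyl group becomes C17.

Key step: step 5

Assumption: compound 3 is drawn as its major trans epimer; both C6 epimers give the same enolate 5 in step 2, so the mixture is carried on.

**Step 1**
Reactants: 1 (R)-(−)-carvone
Product: 3 (5R,6S)-6-methylcarvone, via lithium dienolate 2 (not isolated)
Conditions: LiN(iPr)2 (commercial solution), THF, −78 °C; then MeI, −78 → 0 °C
Reagents that add atoms: iodomethane, CI
Why: kinetic α′-deprotonation of the enone gives the cross-conjugated dienolate, which is C-methylated (enolate alkylation); the new C6 centre is re-enolised in step 2, so its configuration does not matter.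

**Step 2**
Reactants: 3 (5R,6S)-6-methylcarvone; 4 5-iodopent-1-ene
Product: 6 (5S,6S)-2,6-dimethyl-6-(pent-4-en-1-yl)-5-(prop-1-en-2-yl)cyclohex-2-en-1-one, via lithium enolate 5 (not isolated)
Conditions: LiN(iPr)2 (commercial solution), THF, −78 °C; then 4, DMPU, −78 → 23 °C
Reagents that add atoms: none
Why: enolate alkylation of the tetrasubstituted α′-enolate, in which the primary iodide should approach anti to the neighbouring pseudoaxial isopropenyl group, so that the pentenyl arm ends trans and the methyl cis to it (the future 10β-CH3 / 5α-H relationship).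

**Step 3**
Reactants: 6 (5S,6S)-2,6-dimethyl-6-(pent-4-en-1-yl)-5-(prop-1-en-2-yl)cyclohex-2-en-1-one
Product: 7 3(4→18)abeo-11,12,13,14,15,16-hexanorlabda-4(18),7-dien-9-one (trans-fused 6–7 bicycle with C4(CH3)=C18H in the seven-membered ring)
Conditions: second-generation Grubbs catalyst RuCl2(=CHPh)(H2IMes)(PCy3) (cat.), toluene (dilute), 80 °C
Reagents that add atoms: none
Why: ring-closing metathesis of the terminal alkene with the 1,1-disubstituted isopropenyl group should close the trisubstituted cycloheptene because the two arms are trans-vicinal on ring B, the conjugated enone alkene is inert to the catalyst, and loss of ethene drives the closure.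

**Step 4**
Reactants: 7 3(4→18)abeo-11,12,13,14,15,16-hexanorlabda-4(18),7-dien-9-one
Product: 8 4α,18α-epoxy-3(4→18)abeo-11,12,13,14,15,16-hexanorlabd-7-en-9-one
Conditions: mCPBA, NaHCO3, CH2Cl2, 0 °C
Reagents that add atoms: 3-chloroperoxybenzoic acid, OOC(=O)c1cccc(Cl)c1
Why: Prilezhaev epoxidation picks the electron-rich trisubstituted alkene over the electron-poor enone, and oxygen should be delivered to the α face because the angular methyl C20 shields the β face, which fixes the epoxide configuration at C4 and C18.

**Step 5**
Reactants: 8 4α,18α-epoxy-3(4→18)abeo-11,12,13,14,15,16-hexanorlabd-7-en-9-one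
Product: 9 9-oxo-11,12,13,14,15,16-hexanorlabd-7-en-18-al (4α-CHO and 4β-CH3)
Conditions: MeAl(OC6H2-4-Br-2,6-tBu2)2 (2 equiv; from AlMe3 and 4-bromo-2,6-di-tert-butylphenol), CH2Cl2, −78 → −20 °C; aqueous NaF work-up
Reagents that add atoms: none
Why: The aluminium Lewis acid binds the epoxide oxygen, the C4–O bond ionises toward the tertiary centre and the ring bond C18–C3 migrates to C4 anti to the departing oxygen, so that C18 becomes the formyl carbon (Meinwald/semipinacol-type epoxide rearrangement with ring contraction, the reaction type known for 1-methylcycloalkene oxides with this reagent). Ring A (C1–C2–C3–C4–C5–C10) is therefore formed not by a cyclisation but by a 1,2-alkyl shift, a seven-to-six ring contraction driven by relief of medium-ring strain and by C=O formation. The new quaternary centre C4 is controlled by the epoxide configuration: oxygen leaves from the α face and C3 enters from the β face with inversion, which places the formyl group α (equatorial, C18) and the methyl β (axial, C19). The step needs the alkyl shift to beat the 1,2-hydride shift (which would give the ring-retained C18 ketone) and proton loss to an allylic alcohol; the bulky, non-nucleophilic aluminium phenoxide at low temperature is the reagent class that turns trisubstituted epoxides into aldehydes, and the ring bond on C18 can align with the developing empty orbital at C4. The hindered conjugated ketone at C9 is a poorer donor than the epoxide and should take no part.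

**Step 6**
Reactants: 9 9-oxo-11,12,13,14,15,16-hexanorlabd-7-en-18-al
Product: 10 18-hydroxy-11,12,13,14,15,16-hexanorlabd-7-en-9-one
Conditions: NaBH4 (limiting), EtOH–CH2Cl2, −78 → −40 °C
Reagents that add atoms: none
Why: chemoselective borohydride reduction, since the aldehyde is far more electrophilic than the hindered, conjugated C9 ketone flanked by a quaternary carbon.

**Step 7**
Reactants: 10 18-hydroxy-11,12,13,14,15,16-hexanorlabd-7-en-9-one
Product: 11 9-oxo-11,12,13,14,15,16-hexanorlabd-7-en-18-yl acetate
Conditions: Ac2O, pyridine, DMAP (cat.), CH2Cl2, 23 °C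
Reagents that add atoms: acetic anhydride, CC(=O)OC(C)=O
Why: standard DMAP-catalysed acylation of the neopentyl primary alcohol installs the acetate of the target, which is tolerated by all later steps.

**Step 8**
Reactants: 11 9-oxo-11,12,13,14,15,16-hexanorlabd-7-en-18-yl acetate
Product: 12 12,13,14,15,16-pentanorlabda-7,9(11)-dien-18-yl acetate
Conditions: Zn, CH2Br2, TiCl4, THF–CH2Cl2, 0 → 23 °C (Takai–Lombardo methylenation)
Reagents that add atoms: dibromomethane, BrCBr
Why: the non-basic gem-dimetallic methylene reagent methylenates hindered, enolisable ketones and leaves esters alone, so C11 is added to the C9 carbonyl without touching the acetate or forming the dienolate.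

**Step 9**
Reactants: 12 12,13,14,15,16-pentanorlabda-7,9(11)-dien-18-yl acetate; 13 bromoacetone
Product: 15 13-oxo-14,15-dinorlabd-7-en-18-yl acetate, via B-alkyl-9-BBN 14 (not isolated)
Conditions: 9-BBN, THF, 23 → 60 °C; then 13, KOC6H3-2,6-tBu2 (from the phenol and KOtBu), THF, 0 → 23 °C
Reagents that add atoms: none
Why: anti-Markovnikov hydroboration of the exocyclic terminus of the diene puts boron on C11 and hydrogen on C9 from the α face (opposite the axial C20 methyl), which sets C9, and Brown α-alkylation of the bromoacetone enolate (ate complex, 1,2-shift of the primary alkyl with loss of bromide, protonolysis) then joins C11 to C12.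

**Step 10**
Reactants: 15 13-oxo-14,15-dinorlabd-7-en-18-yl acetate; 16 allyl 2-(diethoxyphosphoryl)acetate
Product: 17 allyl 18-acetoxylabda-7,13E-dien-15-oate
Conditions: 16, NaH, THF, 0 → 50 °C; chromatography to remove the minor 13Z isomer
Reagents that add atoms: none
Why: Horner–Wadsworth–Emmons olefination of the methyl ketone should favour the E-trisubstituted enoate (larger chain trans to the ester), and the allyl ester is chosen so that the acid can be freed later without touching the acetate.

**Step 11**
Reactants: 17 allyl 18-acetoxylabda-7,13E-dien-15-oate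
Product: 18 allyl 18-acetoxy-17-hydroxylabda-7,13E-dien-15-oate
Conditions: SeO2 (cat.), tBuOOH, CH2Cl2, 0 → 23 °C
Reagents that add atoms: selenium dioxide, O=[Se]=O (oxygen donor), reoxidised by tert-butyl hydroperoxide, CC(C)(C)OO
Why: selenium dioxide allylic oxidation (ene reaction then [2,3]-shift) acts at the more substituted end of the electron-rich C7=C8 alkene and should take the C17 methyl in preference to the hindered C9 methine, as in related 8-methyl-7-ene decalins, while the conjugated enoate is deactivated.

**Step 12**
Reactants: 18 allyl 18-acetoxy-17-hydroxylabda-7,13E-dien-15-oate; 19 N-isopropylidene-N′-(2-nitrobenzenesulfonyl)hydrazine (IPNBSH)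
Product: 22 allyl 18-acetoxylabda-8(17),13E-dien-15-oate, via N-allylic sulfonylhydrazone 20 (not isolated), via allylic diazene 21 (not isolated)
Conditions: 19, PPh3, EtO2CN=NCO2Et, THF, 0 → 23 °C; then CF3CH2OH–H2O (1:1), 23 °C
Reagents that add atoms: none
Why: Mitsunobu N-alkylation at C17, hydrolysis of the hydrazone and loss of sulfinic acid give the monoalkyl diazene, whose retro-ene loss of N2 delivers hydrogen to C7 and moves the alkene to the exocyclic C8=C17 position (reductive allylic transposition) without creating a stereocentre.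

**Step 13**
Reactants: 22 allyl 18-acetoxylabda-8(17),13E-dien-15-oate
Product: 23 18-acetoxylabda-8(17),13E-dien-15-oic acid
Conditions: Pd(PPh3)4 (cat.), morpholine, THF, 23 °C; dilute acid work-up
Reagents that add atoms: none
Why: palladium-catalysed allyl transfer to morpholine (Tsuji–Trost deallylation) frees the carboxylic acid under neutral conditions that leave the non-allylic acetate, the exocyclic alkene and the E-enoate untouched.

**Compound list**
1 | (R)-(−)-carvone | C=C(C)[C@@H]1CC=C(C)C(=O)C1 | starting material
2 | lithium cross-conjugated dienolate of 1 | C=C(C)[C@@H]1CC=C(C)C(O[Li])=C1 | intermediate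
3 | (5R,6S)-6-methylcarvone (major trans epimer) | C=C(C)[C@@H]1CC=C(C)C(=O)[C@H]1C | intermediate
4 | 5-iodopent-1-ene | C=CCCCI | starting material
5 | lithium enolate of 3 | C=C(C)[C@@H]1CC=C(C)C(O[Li])=C1C | intermediate
6 | (5S,6S)-2,6-dimethyl-6-(pent-4-en-1-yl)-5-(prop-1-en-2-yl)cyclohex-2-en-1-one | C=C(C)[C@@H]1CC=C(C)C(=O)[C@@]1(C)CCCC=C | intermediate
7 | 3(4→18)abeo-11,12,13,14,15,16-hexanorlabda-4(18),7-dien-9-one | CC1=CCCC[C@]2(C)C(=O)C(C)=CC[C@H]21 | intermediate
8 | 4α,18α-epoxy-3(4→18)abeo-11,12,13,14,15,16-hexanorlabd-7-en-9-one | C[C@]12O[C@@H]2CCC[C@]3(C)C(=O)C(C)=CC[C@H]31 | intermediate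
9 | 9-oxo-11,12,13,14,15,16-hexanorlabd-7-en-18-al | O=C[C@]1(C)CCC[C@]2(C)C(=O)C(C)=CC[C@H]21 | intermediate
10 | 18-hydroxy-11,12,13,14,15,16-hexanorlabd-7-en-9-one | OC[C@]1(C)CCC[C@]2(C)C(=O)C(C)=CC[C@H]21 | intermediate
11 | 9-oxo-11,12,13,14,15,16-hexanorlabd-7-en-18-yl acetate | CC(=O)OC[C@]1(C)CCC[C@]2(C)C(=O)C(C)=CC[C@H]21 | intermediate
12 | 12,13,14,15,16-pentanorlabda-7,9(11)-dien-18-yl acetate | CC(=O)OC[C@]1(C)CCC[C@]2(C)C(=C)C(C)=CC[C@H]21 | intermediate
13 | bromoacetone | CC(=O)CBr | starting material
14 | B-(18-acetoxy-12,13,14,15,16-pentanorlabd-7-en-11-yl)-9-borabicyclo[3.3.1]nonane (9α-H) | CC(=O)OC[C@]1(C)CCC[C@]2(C)[C@@H](CB3C4CCCC3CCC4)C(C)=CC[C@H]21 | intermediate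
15 | 13-oxo-14,15-dinorlabd-7-en-18-yl acetate | CC(=O)OC[C@]1(C)CCC[C@]2(C)[C@@H](CCC(C)=O)C(C)=CC[C@H]21 | intermediate
16 | allyl 2-(diethoxyphosphoryl)acetate | C=CCOC(=O)CP(=O)(OCC)OCC | starting material
17 | allyl 18-acetoxylabda-7,13E-dien-15-oate | CC(=O)OC[C@]1(C)CCC[C@]2(C)[C@@H](CC/C(C)=C/C(=O)OCC=C)C(C)=CC[C@H]21 | intermediate
18 | allyl 18-acetoxy-17-hydroxylabda-7,13E-dien-15-oate | CC(=O)OC[C@]1(C)CCC[C@]2(C)[C@@H](CC/C(C)=C/C(=O)OCC=C)C(CO)=CC[C@H]21 | intermediate
19 | N-isopropylidene-N′-(2-nitrobenzenesulfonyl)hydrazine (IPNBSH) | CC(C)=NNS(=O)(=O)c1ccccc1[N+](=O)[O-] | starting material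
20 | N-(C17-allylic) N-isopropylidene sulfonylhydrazone of 18 | CC(=O)OC[C@]1(C)CCC[C@]2(C)[C@@H](CC/C(C)=C/C(=O)OCC=C)C(CN(N=C(C)C)S(=O)(=O)c3ccccc3[N+](=O)[O-])=CC[C@H]21 | intermediate
21 | C17 allylic monoalkyl diazene | CC(=O)OC[C@]1(C)CCC[C@]2(C)[C@@H](CC/C(C)=C/C(=O)OCC=C)C(CN=N)=CC[C@H]21 | intermediate
22 | allyl 18-acetoxylabda-8(17),13E-dien-15-oate | C=C1CC[C@H]2[C@](C)(COC(C)=O)CCC[C@]2(C)[C@H]1CC/C(C)=C/C(=O)OCC=C | intermediate
23 | 18-acetoxylabda-8(17),13E-dien-15-oic acid | C=C1CC[C@H]2[C@](C)(COC(C)=O)CCC[C@]2(C)[C@H]1CC/C(C)=C/C(=O)O | target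

**Step count**
Total steps: 13. Longest linear sequence: 13 steps, all from (R)-carvone.

**Steps most likely to fail**

Step 5. A 1,2-hydride shift from C18 to C4 (giving the ring-retained ketone), or ionisation to a free cation with loss of the anti stereospecificity, may compete with the ring-carbon shift. The fallback uses the hydride shift on purpose and moves the ring contraction to a Favorskii rearrangement.
- From epoxide 8, LiClO4 in hot benzene should give the seven-membered C18 ketone F1.
- Bromination through its more substituted enol (pyridinium tribromide, AcOH) should deliver bromine to C4 from the α face and give the α-bromo ketone F2.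
- NaOMe in MeOH should bond C3 to C4 anti to bromide and expel C18 as the ester carbon, giving the ring-contracted methyl ester F3 with the same C4 configuration as 9.
- LiAlH4 reduces ester and ketone to the diol F4, and MnO2 reoxidises the allylic C9 alcohol, rejoining the route at 10.

Step 4. Facial selectivity of the epoxidation may be poor or reversed in the flexible cycloheptene, which would invert C4 after step 5. If the electrophile prefers the β face, the fallback inverts the outcome through a halohydrin. From 7, NBS in aqueous THF should form the bromonium ion on that same face, with water opening it at tertiary C4 from the α face to give the bromohydrin F5. K2CO3 in MeOH then closes the 4α-alkoxide onto C18 with inversion and returns the α-epoxide 8.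

Step 9. Hydroboration of the hindered conjugated diene may be slow or unselective, and protonolysis of the ate complex may outrun the 1,2-shift to the bromoacetone carbon. The fallback builds C11–C12 by carbonyl olefination.
- From the borane 14, oxidation with NaBO3·4H2O should give the primary alcohol F6.
- Dess–Martin periodinane gives the aldehyde F7, kept free of base to avoid conjugation.
- Wittig reaction with Ph3P=CHC(O)CH3 gives the E-enone F8.
- 1,4-Reduction with [(Ph3P)CuH]6 gives the methyl ketone 15.

**Further compounds**
F1 | step 5 | 3(4→18)abeo-11,12,13,14,15,16-hexanorlabd-7-ene-9,18-dione (4α-CH3) | C[C@@H]1C(=O)CCC[C@]2(C)C(=O)C(C)=CC[C@H]21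
F2 | step 5 | 4α-bromo-3(4→18)abeo-11,12,13,14,15,16-hexanorlabd-7-ene-9,18-dione | C[C@@]1(Br)C(=O)CCC[C@]2(C)C(=O)C(C)=CC[C@H]21
F3 | step 5 | methyl 9-oxo-11,12,13,14,15,16-hexanorlabd-7-en-18-oate | COC(=O)[C@]1(C)CCC[C@]2(C)C(=O)C(C)=CC[C@H]21
F4 | step 5 | 11,12,13,14,15,16-hexanorlabd-7-ene-9β,18-diol | OC[C@]1(C)CCC[C@]2(C)[C@@H](O)C(C)=CC[C@H]21
F5 | step 4 | 18β-bromo-4α-hydroxy-3(4→18)abeo-11,12,13,14,15,16-hexanorlabd-7-en-9-one | C[C@@]1(O)[C@@H](Br)CCC[C@]2(C)C(=O)C(C)=CC[C@H]21
F6 | step 9 | 11-hydroxy-12,13,14,15,16-pentanorlabd-7-en-18-yl acetate | CC(=O)OC[C@]1(C)CCC[C@]2(C)[C@@H](CO)C(C)=CC[C@H]21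
F7 | step 9 | 11-oxo-12,13,14,15,16-pentanorlabd-7-en-18-yl acetate | CC(=O)OC[C@]1(C)CCC[C@]2(C)[C@@H](C=O)C(C)=CC[C@H]21
F8 | step 9 | 13-oxo-14,15-dinorlabda-7,11E-dien-18-yl acetate | CC(=O)OC[C@]1(C)CCC[C@]2(C)[C@@H](/C=C/C(C)=O)C(C)=CC[C@H]21
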